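**Retrosynthetic overview**
1. Target 14 comes from 13 by fluoride removal of the 4'-O-silyl group, and 13 from 12 by alkylation of the free 7-OH (the 5-OH is chelated to C4=O).
2. Ring A of 12 is made last by cutting C7–C8 and C5–C6. This gives pyranone ester 9, whose ester carbon becomes C5 and whose CH2OMe carbon becomes C8, and the acetyl donor 10, which supplies C6 and C7.
3. The feature used is that ring A is a resorcinol: 5-OH and 7-OH flank C6–H, and the methoxy-bearing C8 sits on C8a. This is an acetate unit spliced between an ester carbon on C4a and a methoxymethyl carbon on C8a.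
4. Ring C (the 4-pyranone) comes from cyclodehydration of triketo ester 8, made by aroylation of the dianion of triacylmethane 7 with imidazolide 4. Compound 7 comes from 5 and 6, and 4 from vanillic acid 1.
5. Order of rings: B is bought (vanillic acid), C is closed in step 5, A in step 6.

Key step: step 6

Remark: the target has no stereocentre and no stereogenic double bond, so the request for a single enantiomer places no demand on the route. Ar = 3-methoxy-4-(triisopropylsilyloxy)phenyl. Pyranones are numbered like the flavone they become (O1, aryl at C2, OMe at C3, C4=O, ester at C5, CH2OMe at C6).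

**Route**

Step 1
Reactants: 1 vanillic acid
Product: 3 3-methoxy-4-(triisopropylsilyloxy)benzoic acid, via bis-silylated vanillate 2 (not isolated)
Conditions: TIPSCl (2.4 equiv), imidazole (5 equiv), DMF, rt; then K2CO3, MeOH–THF–H2O, rt; aq. KHSO4 to pH 4
Reagents that add atoms: triisopropylsilyl chloride, CC(C)[Si](Cl)(C(C)C)C(C)C
Why: Silylation of phenol and acid with a silyl chloride and imidazole, then selective carbonate hydrolysis of the far more labile silyl ester, should leave the hindered aryl TIPS ether intact.

Step 2
Reactants: 3 3-methoxy-4-(triisopropylsilyloxy)benzoic acid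
Product: 4 1-[3-methoxy-4-(triisopropylsilyloxy)benzoyl]imidazole
Conditions: CDI (1.1 equiv), CH2Cl2, rt; quick cold-water wash, dry, concentrate
Reagents that add atoms: 1,1'-carbonyldiimidazole, O=C(n1ccnc1)n1ccnc1
Why: Acyl imidazole formation with CDI is driven by loss of CO2, and the wash removes the free imidazole that would otherwise quench the carbanion in step 4.

Step 3
Reactants: 5 methyl 4-methoxyacetoacetate; 6 methoxyacetyl chloride
Product: 7 methyl 4-methoxy-2-(methoxyacetyl)-3-oxobutanoate (a triacylmethane, present as its enol)
Conditions: MgCl2 (1.0 equiv), pyridine (2.0 equiv), CH2Cl2, 0 °C; then 6 (1.0 equiv), 0 °C → rt; 1 M HCl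
Reagents that add atoms: none
Why: Rathke-type soft enolisation gives the magnesium chelate of the β-keto ester, which is acylated at carbon by the acid chloride, and the chelated product does not react further.

Step 4
Reactants: 7 methyl 4-methoxy-2-(methoxyacetyl)-3-oxobutanoate; 4 1-[3-methoxy-4-(triisopropylsilyloxy)benzoyl]imidazole
Product: 8 methyl 5-Ar-4-methoxy-2-(methoxyacetyl)-3,5-dioxopentanoate (mixture of enol tautomers, used crude)
Conditions: 7 (2.0 equiv), LDA (4.1 equiv), THF, −78 → 0 °C; then 4 (1.0 equiv), −78 → −20 °C; aq. HCl
Reagents that add atoms: none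
Why: In this polyanion acylation of the Harris/Huckin–Weiler type, the first equivalent of LDA gives the triacylmethanide and the second removes a proton from one of the two equivalent CH2OMe groups, so the terminal carbanion is the only carbon nucleophile for the imidazolide, and the second equivalent of dianion takes up the acidic proton of the product.

Step 5
Reactants: 8 methyl 5-Ar-4-methoxy-2-(methoxyacetyl)-3,5-dioxopentanoate
Product: 9 methyl 2-Ar-3-methoxy-6-(methoxymethyl)-4-oxo-4H-pyran-5-carboxylate
Conditions: TFA–CH2Cl2 (1:4), 0 °C → rt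
Reagents that add atoms: none
Why: Acid-catalysed cyclodehydration of a 1,3,5-triketone to a 4-pyranone should work because the enol oxygen of one terminal ketone adds to the other protonated ketone, which under Brønsted acid is a better electrophile than the ester, and the aryl TIPS ether tolerates TFA.

Step 6
Reactants: 9 methyl 2-Ar-3-methoxy-6-(methoxymethyl)-4-oxo-4H-pyran-5-carboxylate; 10 N-methoxy-N-methylacetamide
Product: 12 5,7-dihydroxy-3,8,3'-trimethoxy-4'-(triisopropylsilyloxy)flavone, via methyl ketone 11 (not isolated)
Conditions: LDA (1.1 equiv), THF, −78 °C; 10 (1.3 equiv), −78 → −40 °C; LDA (2.6 equiv), −78 → 0 °C; aq. HCl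
Reagents that add atoms: none
Why: LDA removes a proton from the C6 methoxymethyl group of 9, which is vinylogous to both the ring carbonyl and the ester, and the extended enolate adds through that carbon to the Weinreb amide; the second charge of base deprotonates the adduct, which expels lithium N,O-dimethylhydroxylamide to give the enolate of ketone 11 (new bond C7–C8). Further LDA forms the methyl enolate of 11, which attacks the neighbouring ester carbonyl in a 6-exo-trig Claisen closure (new bond C5–C6), and loss of methoxide with double enolisation aromatises ring A as its bis-phenoxide. The closest known reaction type is the tandem acylation and Claisen cyclisation of toluate-type lateral anions to 1,3-dihydroxyarenes, together with the biomimetic cyclisation of β-polyketo esters to resorcinols. No stereocentre is formed. The step needs deprotonation at the single acidic CH2 (nothing else in 9 is acidic) and closure through carbon, not oxygen, of the ketone enolate, which the excess strong base secures by forming the C-nucleophilic dianion. The base is added in two portions so that the enolisable amide never meets a large excess of LDA, and regiochemistry is fixed because the carbanion carbon already carries the methoxy group and sits next to the ester, so the acetyl carbonyl can only become 7-OH and the ester carbonyl 5-OH.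

Step 7
Reactants: 12 5,7-dihydroxy-3,8,3'-trimethoxy-4'-(triisopropylsilyloxy)flavone
Product: 13 5-hydroxy-3,8,3'-trimethoxy-7-(3-methylbut-2-enyloxy)-4'-(triisopropylsilyloxy)flavone
Conditions: prenyl bromide (1.2 equiv), K2CO3 (1.5 equiv), acetone, 45 °C
Reagents that add atoms: prenyl bromide (1-bromo-3-methylbut-2-ene), CC(C)=CCBr
Why: Williamson etherification should be selective for the 7-OH, the most acidic phenol (para to C4=O), because the 5-OH is held in a hydrogen bond to the C4 carbonyl and the 4'-oxygen is silylated.

Step 8
Reactants: 13 5-hydroxy-3,8,3'-trimethoxy-7-(3-methylbut-2-enyloxy)-4'-(triisopropylsilyloxy)flavone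
Product: 14 5,4'-dihydroxy-3,8,3'-trimethoxy-7-prenyloxyflavone
Conditions: TBAF (1.2 equiv), AcOH (1.2 equiv), THF, 0 °C
Reagents that add atoms: none
Why: Fluoride-induced cleavage of the aryl silyl ether, buffered with acetic acid, should leave the prenyl ether, the chelated 5-OH and the flavone untouched.

**Compound list**
1 | vanillic acid | COc1cc(C(=O)O)ccc1O | starting material
2 | triisopropylsilyl 3-methoxy-4-(triisopropylsilyloxy)benzoate | COc1cc(C(=O)O[Si](C(C)C)(C(C)C)C(C)C)ccc1O[Si](C(C)C)(C(C)C)C(C)C | intermediate (not isolated)
3 | 3-methoxy-4-(triisopropylsilyloxy)benzoic acid | COc1cc(C(=O)O)ccc1O[Si](C(C)C)(C(C)C)C(C)C | intermediate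
4 | 1-[3-methoxy-4-(triisopropylsilyloxy)benzoyl]imidazole | COc1cc(C(=O)n2ccnc2)ccc1O[Si](C(C)C)(C(C)C)C(C)C | intermediate
5 | methyl 4-methoxyacetoacetate | COCC(=O)CC(=O)OC | starting material
6 | methoxyacetyl chloride | COCC(=O)Cl | starting material
7 | methyl 4-methoxy-2-(methoxyacetyl)-3-oxobutanoate (drawn as keto form) | COCC(=O)C(C(=O)OC)C(=O)COC | intermediate
8 | methyl 4-methoxy-2-(methoxyacetyl)-5-[3-methoxy-4-(triisopropylsilyloxy)phenyl]-3,5-dioxopentanoate (drawn as keto form; enol tautomers, no fixed configuration) | COCC(=O)C(C(=O)OC)C(=O)C(OC)C(=O)c1ccc(O[Si](C(C)C)(C(C)C)C(C)C)c(OC)c1 | intermediate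
9 | methyl 3-methoxy-6-(methoxymethyl)-2-[3-methoxy-4-(triisopropylsilyloxy)phenyl]-4-oxo-4H-pyran-5-carboxylate | COCc1oc(-c2ccc(O[Si](C(C)C)(C(C)C)C(C)C)c(OC)c2)c(OC)c(=O)c1C(=O)OC | intermediate
10 | N-methoxy-N-methylacetamide | CC(=O)N(C)OC | starting material
11 | methyl 3-methoxy-6-(1-methoxy-2-oxopropyl)-2-[3-methoxy-4-(triisopropylsilyloxy)phenyl]-4-oxo-4H-pyran-5-carboxylate (formed as its lithium enolate; racemic if protonated) | CC(=O)C(OC)c1oc(-c2ccc(O[Si](C(C)C)(C(C)C)C(C)C)c(OC)c2)c(OC)c(=O)c1C(=O)OC | intermediate (not isolated)
12 | 5,7-dihydroxy-3,8,3'-trimethoxy-4'-(triisopropylsilyloxy)flavone | COc1cc(-c2oc3c(OC)c(O)cc(O)c3c(=O)c2OC)ccc1O[Si](C(C)C)(C(C)C)C(C)C | intermediate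
13 | 5-hydroxy-3,8,3'-trimethoxy-7-(3-methylbut-2-enyloxy)-4'-(triisopropylsilyloxy)flavone | COc1cc(-c2oc3c(OC)c(OCC=C(C)C)cc(O)c3c(=O)c2OC)ccc1O[Si](C(C)C)(C(C)C)C(C)C | intermediate
14 | 5,4'-dihydroxy-3,8,3'-trimethoxy-7-prenyloxyflavone | COc1cc(-c2oc3c(OC)c(OCC=C(C)C)cc(O)c3c(=O)c2OC)ccc1O | target

**Step count and risk**
Total steps: 8. Longest linear sequence: 7 (steps 1, 2, 4, 5, 6, 7, 8 from vanillic acid).

Step 6 (ring A annulation). The addition of the stabilised carbanion to the amide may reverse on warming, the amide may be enolised by the excess base, or the ketone enolate may close through oxygen onto the ester (enol lactone) faster than the methyl carbon does. The fallback sets out from 9 and returns at 12, making the same two bonds in the opposite order with the polarity at C7 inverted. The methyl ester of 9 would be cleaved with Me3SnOH (1,2-dichloroethane, 80 °C) to 3-methoxy-6-(methoxymethyl)-2-Ar-4-oxo-4H-pyran-5-carboxylic acid F1. Activation with CDI and reaction with magnesium methyl malonate (Masamune–Brooks homologation) should give the β-keto ester methyl 3-[3-methoxy-6-(methoxymethyl)-2-Ar-4-oxo-4H-pyran-5-yl]-3-oxopropanoate F2, which already holds the C5–C6 bond. LDA (2.2 equiv, THF, −78 → 0 °C) would then deprotonate the β-keto ester and the methoxymethyl group, and the C8 carbanion should close onto the terminal ester (Dieckmann condensation, C7–C8). Loss of methanol and tautomerisation give 12.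

Step 4 (polyanion aroylation). The dianion may form incompletely, proton transfer from the more acidic product may stop the acylation at partial conversion, or the acyl group may be transferred to oxygen. The fallback sets out from 7 and returns at 8 by aldol addition and oxidation. Vanillin would be silylated (TIPSCl, imidazole, DMF) to 3-methoxy-4-(triisopropylsilyloxy)benzaldehyde F3. The dianion of 7 (LDA, 2.1 equiv, THF, −78 °C) should add to this aldehyde without forming an acidic product, giving the aldol adduct methyl 5-hydroxy-4-methoxy-2-(methoxyacetyl)-5-Ar-3-oxopentanoate F4 as a mixture of diastereomers. Dess–Martin periodinane (NaHCO3, CH2Cl2) would oxidise the benzylic alcohol to give 8.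

Step 5 (pyranone closure). The enol oxygen may close onto the ester carbonyl with loss of methanol (a 3-acyl-4-hydroxy-2-pyranone) instead of onto the ketone, or the acid may remove the silyl ether. The fallback sets out from 7 and returns at 9, forming the ring O–C2 bond from an alcohol and dehydrogenating afterwards. The aldol adduct F4 of the step 4 fallback is not oxidised. Catalytic TsOH (CH2Cl2, rt) should close its benzylic hydroxyl onto the enolised methoxyacetyl carbonyl with loss of water, giving methyl 3-methoxy-6-(methoxymethyl)-2-Ar-4-oxo-2,3-dihydro-4H-pyran-5-carboxylate F5 (racemic diastereomers; both centres are removed next). DDQ (dioxane, 80 °C) would dehydrogenate it to 9, as in the flavanone-to-flavone oxidation.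

**Further compounds**
F1 | step 6 | 3-methoxy-6-(methoxymethyl)-2-[3-methoxy-4-(triisopropylsilyloxy)phenyl]-4-oxo-4H-pyran-5-carboxylic acid | COCc1oc(-c2ccc(O[Si](C(C)C)(C(C)C)C(C)C)c(OC)c2)c(OC)c(=O)c1C(=O)O
F2 | step 6 | methyl 3-[3-methoxy-6-(methoxymethyl)-2-[3-methoxy-4-(triisopropylsilyloxy)phenyl]-4-oxo-4H-pyran-5-yl]-3-oxopropanoate | COCc1oc(-c2ccc(O[Si](C(C)C)(C(C)C)C(C)C)c(OC)c2)c(OC)c(=O)c1C(=O)CC(=O)OC
F3 | step 4 | 3-methoxy-4-(triisopropylsilyloxy)benzaldehyde | COc1cc(C=O)ccc1O[Si](C(C)C)(C(C)C)C(C)C
F4 | step 4 | methyl 5-hydroxy-4-methoxy-2-(methoxyacetyl)-5-[3-methoxy-4-(triisopropylsilyloxy)phenyl]-3-oxopentanoate (diastereomer mixture, racemic) | COCC(=O)C(C(=O)OC)C(=O)C(OC)C(O)c1ccc(O[Si](C(C)C)(C(C)C)C(C)C)c(OC)c1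
F5 | step 5 | methyl 3-methoxy-6-(methoxymethyl)-2-[3-methoxy-4-(triisopropylsilyloxy)phenyl]-4-oxo-2,3-dihydro-4H-pyran-5-carboxylate (racemic diastereomers) | COCC1=C(C(=O)OC)C(=O)C(OC)C(c2ccc(O[Si](C(C)C)(C(C)C)C(C)C)c(OC)c2)O1
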